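**Retrosynthetic overview**
1. Ring B (the pyridone) is opened at both of its C–N bonds, N1–C2 and N1–C8a. This gives ammonia and a 1-(2-fluorophenyl)-1,3-diketone that already carries the whole side chain.
2. The 1,3-diketone is cut at C2–C3 (crossed Claisen) into 2'-fluoroacetophenone and methyl 13-hydroxy-13-methyltetradecanoate.
3. The hydroxy ester comes from twofold methyl addition to one end of symmetrical dimethyl tridecanedioate, whose eleven CH2 groups are exactly the tether.
4. Ring order: ring A (benzene) is bought. Ring B is the only ring made and is closed in the last step. No protecting groups are used.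

Assumption: the target has no stereocentre, because the carbinol carbon bears two identical methyl groups. The achiral compound itself is therefore the goal, drawn as the 4(1H)-quinolone tautomer of the given SMILES.

**Route**

Step 1
Reactants: 1 dimethyl tridecanedioate
Product: 3 methyl 13-hydroxy-13-methyltetradecanoate, via keto ester 2 (not isolated)
Conditions: 1 (3.0 equiv), MeMgBr (2.0 equiv, added over 1 h), THF, −20 to 0 °C; then cold 1 M HCl; excess 1 recovered
Reagents that add atoms: methylmagnesium bromide, C[Mg]Br
Why: Twofold Grignard addition to an ester, in which keto ester 2 from the first addition is far more electrophilic than any ester group and is consumed at once, while the threefold excess of the cheap symmetrical diester holds the statistical mono:bis ratio near 10:1; the new carbinol carbon bears two identical methyl groups, so no stereocentre arises.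

Step 2
Reactants: 3 methyl 13-hydroxy-13-methyltetradecanoate; 4 1-(2-fluorophenyl)ethan-1-one (2'-fluoroacetophenone)
Product: 5 1-(2-fluorophenyl)-15-hydroxy-15-methylhexadecane-1,3-dione
Conditions: NaH (3.2 equiv), THF, 0 °C; slow addition of 4 (1.3 equiv), 55 °C, 6 h; then cold 1 M HCl
Reagents that add atoms: none
Why: Crossed Claisen condensation, in which the sodium enolate of 4 (the most acidic carbon acid present) is acylated by the methyl ester of 3 and irreversible deprotonation of the 1,3-diketone drives the equilibrium, while the hindered tertiary alkoxide stays a spectator and the C–F bond survives at 55 °C because the aroyl group is tied up as an electron-rich enolate; no stereocentre is formed.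

Step 3
Reactants: 5 1-(2-fluorophenyl)-15-hydroxy-15-methylhexadecane-1,3-dione
Product: 7 2-(12-hydroxy-12-methyltridecyl)quinolin-4(1H)-one, via Z-enaminone 6 (not isolated)
Conditions: NH4OAc (6 equiv), EtOH, 70 °C, 3 h; evaporate, water wash, toluene azeotrope; then K2CO3 (3 equiv), 4 Å MS, DMSO, 120 °C, 14 h
Reagents that add atoms: ammonium acetate, CC(=O)[O-].[NH4+]
Why: Proposed new method: a metal-free [5+1] double C–N annulation with ammonia as the only nitrogen donor, in which NH3 condenses reversibly and ends up at the unconjugated, more electrophilic C3 carbonyl as the hydrogen-bonded Z-enaminone 6 (the C1 regioisomer cannot cyclise and drains back), water is then removed so that no diketone enolate is left to close through oxygen to the chromone, carbonate in DMSO deprotonates N–H, rotation about C1–C2 brings the nitrogen anion over the C–F carbon, and addition–elimination (SNAr, activated by the ortho acyl group, fluoride lost as KF) closes ring B with the aromatic quinolone as the driving force; the closest known reaction types are the Grohe–Heitzer enaminone SNAr cyclisation and the tandem aza-Michael/SNAr amination of 2-fluorophenyl ynones with primary amines, neither shown with ammonia on a free 2-alkyl 1,3-diketone whose ring bears a single fluorine and no further activation; the tertiary alcohol is inert to carbonate and no stereocentre is formed.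

**Compound list**
1 | dimethyl tridecanedioate | COC(=O)CCCCCCCCCCCC(=O)OC | starting material
2 | methyl 13-oxotetradecanoate | COC(=O)CCCCCCCCCCCC(C)=O | intermediate
3 | methyl 13-hydroxy-13-methyltetradecanoate | COC(=O)CCCCCCCCCCCC(C)(C)O | intermediate
4 | 1-(2-fluorophenyl)ethan-1-one | CC(=O)c1ccccc1F | starting material
5 | 1-(2-fluorophenyl)-15-hydroxy-15-methylhexadecane-1,3-dione | CC(C)(O)CCCCCCCCCCCC(=O)CC(=O)c1ccccc1F | intermediate
6 | (Z)-3-amino-1-(2-fluorophenyl)-15-hydroxy-15-methylhexadec-2-en-1-one | CC(C)(O)CCCCCCCCCCC/C(N)=C/C(=O)c1ccccc1F | intermediate
7 | 2-(12-hydroxy-12-methyltridecyl)quinolin-4(1H)-one | CC(C)(O)CCCCCCCCCCCc1cc(=O)c2ccccc2[nH]1 | target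

**Step count and risks**
Total steps: 3. Longest linear sequence: 3. Every step builds a skeletal bond, and there are no protecting groups or redox adjustments.

Step 3 (the new annulation) is the most likely to fail. The enaminone carbonyl is only a modest SNAr activator. Any water returns 6 to the diketone, which then closes through oxygen to the chromone.
- The fallback uses known chemistry. It sets out from 3 and comes back at 7.
- Ammonolysis of 3 (7 M NH3 in MeOH, cat. NaOMe, sealed tube, 80 °C) gives 13-hydroxy-13-methyltetradecanamide F1.
- Pd-catalysed N-arylation of F1 with 2'-bromoacetophenone (Pd2(dba)3, Xantphos, Cs2CO3, 1,4-dioxane, 100 °C) gives N-(2-acetylphenyl)-13-hydroxy-13-methyltetradecanamide F2.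
- NaOH in 1,4-dioxane at 110 °C then closes ring B by Camps cyclisation to 7.

Step 2 is the second risk. The unactivated, enolisable ester may acylate slowly, so that self-aldol of 4 or early chromone formation takes over.
- The fallback reverses the donor and acceptor roles. It sets out from 3 and comes back at 5.
- MeNH(OMe)·HCl with iPrMgCl in THF at −10 °C converts 3 into 13-hydroxy-N-methoxy-N,13-dimethyltetradecanamide F3.
- MeMgBr converts F3 into 14-hydroxy-14-methylpentadecan-2-one F4.
- F4 is acylated at its methyl terminus by the non-enolisable methyl 2-fluorobenzoate (NaH, THF, 50 °C) to give 5.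

Step 1 is the third risk. The outcome is only statistical, and 3 must be separated from recovered 1 and from the diol.
- The fallback tells the two ends apart chemically. It sets out from 1 and comes back at 3.
- Ba(OH)2 (0.5 equiv) in MeOH precipitates the barium salt of the half ester and so withdraws it from further hydrolysis. Acidification gives 13-methoxy-13-oxotridecanoic acid F5.
- MeMgBr (3.5 equiv, THF, 0 °C) attacks only the ester, because the magnesium carboxylate is inert. This gives 13-hydroxy-13-methyltetradecanoic acid F6.
- MeI and K2CO3 in DMF return 3.

**Further compounds**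
F1 | step 3 | 13-hydroxy-13-methyltetradecanamide | CC(C)(O)CCCCCCCCCCCC(N)=O
F2 | step 3 | N-(2-acetylphenyl)-13-hydroxy-13-methyltetradecanamide | CC(C)(O)CCCCCCCCCCCC(=O)Nc1ccccc1C(C)=O
F3 | step 2 | 13-hydroxy-N-methoxy-N,13-dimethyltetradecanamide | CON(C)C(=O)CCCCCCCCCCCC(C)(C)O
F4 | step 2 | 14-hydroxy-14-methylpentadecan-2-one | CC(=O)CCCCCCCCCCCC(C)(C)O
F5 | step 1 | 13-methoxy-13-oxotridecanoic acid | COC(=O)CCCCCCCCCCCC(=O)O
F6 | step 1 | 13-hydroxy-13-methyltetradecanoic acid | CC(C)(O)CCCCCCCCCCCC(=O)O
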